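The 14-membered carbocycle (ring A) is cut at C13–C14, the sp2–sp3 bond that links the exocyclic (E)-alkylidene carbon C13 of the γ-lactone (ring B, C10–C11–C12–C20–O) to the C14 methylene beside C1. A palladium-catalysed alkyl–alkenyl Negishi coupling of the C14 alkylzinc with the C13 (E)-enol triflate, activated by the lactone carbonyl C20, closes ring A in one operation with retention of alkene geometry and without touching a stereocentre. The precursor is an open chain that carries the C14 iodide, the C13 triflate and the C5/C7 diketone masked as an isoxazole; C1, C3 and C4 stem from (S)-carvone oxide, C10 from a D-glutamate-derived lactone.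

Key step: step 13

Numbering: C1 = CH bearing isopropenyl; C2; C3–C4 = epoxide (C4 bears CH3); C5 and C7 = ketones; C6; C8 = CH(CO2Me); C9; C10 = lactone O–CH; C11; C12=C13; C14; C20 = lactone C=O.

Assumption: C8 is the α-carbon of a β-keto ester and epimerises through its enol, so the (8S) arrangement of the target is taken to be the thermodynamically favoured one in ring A; 14–24 are therefore carried as pairs of C8 epimers and C8 is fixed by equilibration in step 15.

Remark: lactone 10 is a catalogue compound; it is the lactone obtained from D-glutamic acid by nitrous acid deamination (retention) and borane reduction.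

Step 1
Reactants: 1 (S)-(+)-carvone
Product: 2 trans-carvone oxide (1S,4S,6S)
Conditions: 30% aq. H2O2, NaOH (cat.), MeOH, 0 °C
Reagents that add atoms: hydrogen peroxide, OO
Why: Weitz–Scheffer nucleophilic epoxidation of the enone, in which hydroperoxide adds to the β-carbon on the face anti to the isopropenyl group, so that C3 and C4 are set with the epoxide trans to isopropenyl, while the isolated alkene is inert to alkaline H2O2.

Step 2
Reactants: 2 trans-carvone oxide
Product: 4 3-hydroxy-trans-carvone oxide (both C3 carbinol epimers), via potassium enolate 3 (not isolated)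
Conditions: KN(SiMe3)2, THF, −78 °C; then 2-(phenylsulfonyl)-3-phenyloxaziridine, −78 °C; AcOH
Reagents that add atoms: 2-(phenylsulfonyl)-3-phenyloxaziridine, O=S(=O)(N1OC1c1ccccc1)c1ccccc1
Why: Davis hydroxylation of the enolate, which can form only on the CH2 side because the other α-carbon is the fully substituted epoxide carbon; the new carbinol centre is not controlled and is destroyed in step 3.

Step 3
Reactants: 4 3-hydroxy-trans-carvone oxide
Product: 6 methyl (2S,3S)-3-[(2R)-2-(hydroxymethyl)-3-methylbut-3-en-1-yl]-2-methyloxirane-2-carboxylate, via aldehyde ester 5 (not isolated)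
Conditions: Pb(OAc)4, MeOH/PhH (1:1), 0 °C; Celite filtration; then NaBH4, MeOH, −40 °C
Reagents that add atoms: methanol, CO
Why: Criegee-type Pb(OAc)4 cleavage of the α-ketol in methanol opens the ring between the carbonyl carbon (to the C5 methyl ester) and the carbinol carbon (to the C14 aldehyde) with all carbons kept, and immediate borohydride reduction of the aldehyde, much faster than that of the glycidic ester, removes the epimerisable β,γ-unsaturated aldehyde before C1 can scramble.

Step 4
Reactants: 6 hydroxy ester
Product: 7 methyl (2S,3S)-3-[(2R)-2-(iodomethyl)-3-methylbut-3-en-1-yl]-2-methyloxirane-2-carboxylate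
Conditions: PPh3, I2, imidazole, CH2Cl2, 0 °C
Reagents that add atoms: iodine, II
Why: Appel iodination of the primary alcohol (SN2 at CH2, no stereocentre involved) under buffered neutral conditions, done at once so that the 4,5-epoxy alcohol cannot close to a tetrahydrofuran.

Step 5
Reactants: 7 iodo ester
Product: 8 (2S,3S)-3-[(2R)-2-(iodomethyl)-3-methylbut-3-en-1-yl]-2-methyloxirane-2-carbaldehyde
Conditions: i-Bu2AlH (1.05 equiv), CH2Cl2, −78 °C; MeOH, then aq. KNaC4H4O6
Reagents that add atoms: none
Why: Partial ester reduction with i-Bu2AlH, in which the chelated aluminium hemiacetal of the α-alkoxy ester persists at −78 °C until work-up; the aldehyde has no α-hydrogen and the alkyl iodide is inert at this temperature.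

Step 6
Reactants: 8 epoxy aldehyde
Product: 9 (2R,3S)-2-ethynyl-3-[(2R)-2-(iodomethyl)-3-methylbut-3-en-1-yl]-2-methyloxirane
Conditions: dimethyl (1-diazo-2-oxopropyl)phosphonate, K2CO3, MeOH, 0 °C → rt
Reagents that add atoms: dimethyl (1-diazo-2-oxopropyl)phosphonate, COP(=O)(OC)C(=[N+]=[N-])C(C)=O
Why: Ohira–Bestmann form of the Seyferth–Gilbert homologation (olefination, loss of N2, 1,2-shift in the alkylidene carbene) adds C6 and makes the C5≡C6 terminal alkyne; the α-carbon is quaternary and the hindered primary iodide should survive the weakly basic methanol.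

Step 7
Reactants: 10 (5R)-5-(hydroxymethyl)oxolan-2-one
Product: 11 [(2R)-5-oxooxolan-2-yl]methyl trifluoromethanesulfonate
Conditions: Tf2O, 2,6-lutidine, CH2Cl2, −78 → −40 °C; cold aqueous wash, used at once
Reagents that add atoms: trifluoromethanesulfonic anhydride, O=S(=O)(OS(=O)(=O)C(F)(F)F)C(F)(F)F
Why: O-sulfonylation of a primary alcohol with Tf2O and a hindered pyridine base at low temperature, which leaves C10 untouched.

Step 8
Reactants: 11 lactone triflate, 12 methyl 3,3-dimethoxypropanoate
Product: 14 methyl 2-(dimethoxymethyl)-3-[(2R)-5-oxooxolan-2-yl]propanoate (C8 epimer pair), via lithium enolate 13 (not isolated)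
Conditions: 12, LiN(i-Pr)2, THF, −78 °C; then 11, THF/DMPU, −78 °C; AcOH at −78 °C
Reagents that add atoms: none
Why: SN2 alkylation of a lithium ester enolate by a primary triflate, fast enough at −78 °C that the β-methoxy enolate neither eliminates methoxide nor attacks the lactone carbonyl; C8 forms without control as an epimer pair (see assumption).

Step 9
Reactants: 14 acetal ester
Product: 15 methyl 2-[(hydroxyimino)methyl]-3-[(2R)-5-oxooxolan-2-yl]propanoate (C8 epimers, oxime E/Z)
Conditions: NH2OH·HCl, MeOH/H2O (4:1), 40 °C
Reagents that add atoms: hydroxylamine hydrochloride, NO.Cl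
Why: Acid-mediated exchange of the dimethyl acetal for the oxime (oxime formation), run unbuffered so that the oxime hydroxyl should not close onto the neighbouring ester.

Step 10
Reactants: 15 oxime, 9 iodo alkyne
Product: 18 methyl 2-{5-[(2S,3S)-3-[(2R)-2-(iodomethyl)-3-methylbut-3-en-1-yl]-2-methyloxiran-2-yl]-1,2-oxazol-3-yl}-3-[(2R)-5-oxooxolan-2-yl]propanoate (C8 epimer pair), via hydroximoyl chloride 16 (not isolated), via nitrile oxide 17 (not isolated)
Conditions: 15 (1.5 equiv), NCS (1.5 equiv), DMF, 25 °C; then 9, Et3N (syringe pump), 0 → 25 °C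
Reagents that add atoms: none
Why: Huisgen 1,3-dipolar cycloaddition of a nitrile oxide (oxime chlorination, then dehydrochlorination) to a terminal alkyne, which for steric and frontier-orbital reasons gives the 3,5-disubstituted isoxazole with oxygen on C5 and nitrogen on C7; NCS is consumed before 9 is added, so the isopropenyl group sees no electrophilic chlorine.

Step 11
Reactants: 18 isoxazole iodide
Product: 20 C12 hydroxymethylidene lactone (enol form of the C13 aldehyde; C8 epimer pair), via dilithium dienolate 19 (not isolated)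
Conditions: LiN(i-Pr)2 (2.3 equiv), THF, −78 °C; then HCO2CH2CF3, −78 °C; AcOH
Reagents that add atoms: 2,2,2-trifluoroethyl formate, O=COCC(F)(F)F
Why: Claisen-type C-formylation within a dianion, where the second-formed and more reactive lactone enolate at C12 is acylated in preference to the stabilised, hindered C8 enolate and the acidic product then takes up the remaining charge; iodide and epoxide are protected by the low temperature.

Step 12
Reactants: 20 hydroxymethylidene lactone
Product: 21 seco C14 iodide / C13 (E)-enol triflate with isoxazole-masked diketone (C8 epimer pair)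
Conditions: PhNTf2, Et3N, DMAP (cat.), CH2Cl2, 0 °C
Reagents that add atoms: N-phenylbis(trifluoromethanesulfonimide), O=S(=O)(N(c1ccccc1)S(=O)(=O)C(F)(F)F)C(F)(F)F
Why: O-triflation of the ammonium enolate of an α-formyl lactone; with no chelating metal the enolate oxygen lies anti to the lactone carbonyl, so the thermodynamically preferred (E)-enol triflate (OTf cis to C11) should form.

Step 13
Reactants: 21 seco iodide / enol triflate
Product: 23 isoxazole-bridged 14-membered macrocycle (1R,3S,4S,10S,12E; C8 epimer pair), via alkylzinc iodide 22 (not isolated)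
Conditions: Zn dust (activated with BrCH2CH2Br/Me3SiCl), LiCl, THF, 30 °C; then slow addition to Pd(dppf)Cl2 (10 mol%), THF/NMP, 50 °C, final 2 mM
Reagents that add atoms: none
Why: Zinc inserts into the primary C14–I bond to give the LiCl-solubilised alkylzinc iodide 22, zerovalent palladium adds oxidatively to the C13–OTf bond, transmetalation gives an alkyl(alkenyl)palladium species and reductive elimination forms C13–C14. The closest known reaction type is the intramolecular alkyl–alkenyl Negishi macrocyclization of an alkylzinc halide with an alkenyl triflate or iodide. Ring A is closed as a 14-membered macrocycle by reductive elimination from a 15-membered palladacycle, the new σ-bond ending on sp2 carbon C13 so that C12=C13 becomes endocyclic to ring A and stays exocyclic to ring B. No stereocentre is formed, and C1, C3, C4 and C10 are remote from the reacting carbons. The step needs retention of the (E)-geometry, which oxidative addition and reductive elimination at sp2 carbon provide, and ring closure in preference to oligomerisation, protonation and β-hydride elimination: slow addition keeps 22 dilute, the wide-bite-angle dppf ligand speeds reductive elimination, the triflate is activated by conjugation with C20, and the isoxazole keeps the C5/C7 diketone from quenching the organozinc.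

Step 14
Reactants: 23 isoxazole macrocycle
Product: 24 (Z)-enaminone macrocycle (NH2 on C7, ketone at C5; C8 epimer pair)
Conditions: Mo(CO)6, MeCN/H2O (10:1), 80 °C
Reagents that add atoms: none
Why: Mo(CO)6-mediated reductive cleavage of the isoxazole N–O bond (N-coordination, N–O insertion, hydrolysis) gives the hydrogen-bonded β-amino enone and should leave the alkylidene lactone, the isopropenyl group and the epoxide alone.

Step 15
Reactants: 24 enaminone macrocycle
Product: 25 CNP0108136.1 (1R,3S,4S,8S,10S,12E)
Conditions: 10% aq. oxalic acid, THF, 0 → 23 °C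
Reagents that add atoms: water, O
Why: Hydrolysis of the vinylogous amide (C-protonation, addition of water at C7, loss of ammonia) with a weak non-nucleophilic acid that should spare the epoxide; the β-keto ester methine C8 then equilibrates through its enol to the favoured (8S) arrangement under thermodynamic control (see assumption).

Compound list

1 | (S)-(+)-carvone, (5S)-2-methyl-5-(prop-1-en-2-yl)cyclohex-2-en-1-one | C=C(C)[C@@H]1CC(=O)C(C)=CC1 | starting material
2 | trans-carvone oxide, (1S,4S,6S)-1-methyl-4-(prop-1-en-2-yl)-7-oxabicyclo[4.1.0]heptan-2-one | C=C(C)[C@@H]1CC(=O)[C@@]2(C)O[C@H]2C1 | intermediate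
3 | potassium enolate of 2 (enolate towards the CH2 carbon) | C=C(C)[C@@H]1C=C([O-])[C@@]2(C)O[C@H]2C1.[K+] | intermediate
4 | (1S,4R,6S)-3-hydroxy-1-methyl-4-(prop-1-en-2-yl)-7-oxabicyclo[4.1.0]heptan-2-one, both C3 epimers | C=C(C)[C@@H]1C(O)C(=O)[C@@]2(C)O[C@H]2C1 | intermediate
5 | methyl (2S,3S)-3-[(2R)-2-formyl-3-methylbut-3-en-1-yl]-2-methyloxirane-2-carboxylate | O=C[C@@H](C(C)=C)C[C@@H]1O[C@]1(C)C(=O)OC | intermediate
6 | methyl (2S,3S)-3-[(2R)-2-(hydroxymethyl)-3-methylbut-3-en-1-yl]-2-methyloxirane-2-carboxylate | OC[C@@H](C(C)=C)C[C@@H]1O[C@]1(C)C(=O)OC | intermediate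
7 | methyl (2S,3S)-3-[(2R)-2-(iodomethyl)-3-methylbut-3-en-1-yl]-2-methyloxirane-2-carboxylate | IC[C@@H](C(C)=C)C[C@@H]1O[C@]1(C)C(=O)OC | intermediate
8 | (2S,3S)-3-[(2R)-2-(iodomethyl)-3-methylbut-3-en-1-yl]-2-methyloxirane-2-carbaldehyde | IC[C@@H](C(C)=C)C[C@@H]1O[C@]1(C)C=O | intermediate
9 | (2R,3S)-2-ethynyl-3-[(2R)-2-(iodomethyl)-3-methylbut-3-en-1-yl]-2-methyloxirane | IC[C@@H](C(C)=C)C[C@@H]1O[C@]1(C)C#C | intermediate
10 | (5R)-5-(hydroxymethyl)oxolan-2-one | OC[C@H]1CCC(=O)O1 | starting material
11 | [(2R)-5-oxooxolan-2-yl]methyl trifluoromethanesulfonate | O=S(=O)(OC[C@H]1CCC(=O)O1)C(F)(F)F | intermediate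
12 | methyl 3,3-dimethoxypropanoate | COC(CC(=O)OC)OC | starting material
13 | lithium enolate of 12 | COC(OC)C=C(OC)[O-].[Li+] | intermediate
14 | methyl 2-(dimethoxymethyl)-3-[(2R)-5-oxooxolan-2-yl]propanoate, C8 epimer pair | COC(OC)C(C(=O)OC)C[C@H]1CCC(=O)O1 | intermediate
15 | methyl 2-[(hydroxyimino)methyl]-3-[(2R)-5-oxooxolan-2-yl]propanoate, C8 epimer pair | ON=CC(C(=O)OC)C[C@H]1CCC(=O)O1 | intermediate
16 | methyl 3-chloro-3-(hydroxyimino)-2-{[(2R)-5-oxooxolan-2-yl]methyl}propanoate | ON=C(Cl)C(C(=O)OC)C[C@H]1CCC(=O)O1 | intermediate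
17 | nitrile oxide from 16 (C7 = nitrile oxide carbon) | [O-][N+]#CC(C(=O)OC)C[C@H]1CCC(=O)O1 | intermediate
18 | methyl 2-{5-[(2S,3S)-3-[(2R)-2-(iodomethyl)-3-methylbut-3-en-1-yl]-2-methyloxiran-2-yl]-1,2-oxazol-3-yl}-3-[(2R)-5-oxooxolan-2-yl]propanoate, C8 epimer pair | IC[C@@H](C(C)=C)C[C@@H]1O[C@]1(C)c2cc(no2)C(C(=O)OC)C[C@H]3CCC(=O)O3 | intermediate
19 | dilithium dienolate of 18 (C8 ester enolate and C12 lactone enolate) | IC[C@@H](C(C)=C)C[C@@H]1O[C@]1(C)c2cc(no2)C(=C([O-])OC)C[C@H]3CC=C([O-])O3.[Li+].[Li+] | intermediate
20 | 18 with a hydroxymethylidene group on C12 of the lactone [(2S)-4-(hydroxymethylidene)-5-oxooxolan-2-yl], C8 epimer pair | IC[C@@H](C(C)=C)C[C@@H]1O[C@]1(C)c2cc(no2)C(C(=O)OC)C[C@H]3CC(=CO)C(=O)O3 | intermediate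
21 | methyl 2-{5-[(2S,3S)-3-[(2R)-2-(iodomethyl)-3-methylbut-3-en-1-yl]-2-methyloxiran-2-yl]-1,2-oxazol-3-yl}-3-[(2S,4E)-5-oxo-4-{[(trifluoromethanesulfonyl)oxy]methylidene}oxolan-2-yl]propanoate, C8 epimer pair | IC[C@@H](C(C)=C)C[C@@H]1O[C@]1(C)c2cc(no2)C(C(=O)OC)C[C@H]3C/C(=C\OS(=O)(=O)C(F)(F)F)C(=O)O3 | intermediate
22 | C14 alkylzinc iodide of 21 | I[Zn]C[C@@H](C(C)=C)C[C@@H]1O[C@]1(C)c2cc(no2)C(C(=O)OC)C[C@H]3C/C(=C\OS(=O)(=O)C(F)(F)F)C(=O)O3 | intermediate
23 | isoxazole-bridged macrocycle (isoxazole C3 on C8, C5 on C4; 1R,3S,4S,10S,12E), C8 epimer pair | C=C(C)[C@@H]1C/C=C2\C[C@H](CC(C(=O)OC)c4cc(on4)[C@@]3(C)O[C@H]3C1)OC2=O | intermediate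
24 | (Z)-7-amino-6-en-5-one macrocycle (enaminone), C8 epimer pair | C=C(C)[C@@H]1C/C=C2\C[C@H](CC(C(=O)OC)/C(N)=C/C(=O)[C@@]3(C)O[C@H]3C1)OC2=O | intermediate
25 | CNP0108136.1 (1R,3S,4S,8S,10S,12E) | C=C(C)[C@@H]1C/C=C2\C[C@H](C[C@H](C(=O)OC)C(=O)CC(=O)[C@@]3(C)O[C@H]3C1)OC2=O | target

Total step count: 15. Longest linear sequence: 12 steps (steps 1–6 and 10–15, from (S)-carvone).

Steps most likely to fail

Step 13. The organozinc may be protonated before it couples, intermolecular coupling may outrun ring closure, β-hydride elimination may follow transmetalation, and zinc salts may open the epoxide. Fallback: the preformed organometallic is abandoned and 21 is cyclised by a nickel-catalysed reductive cross-electrophile coupling (NiBr2·glyme, 4,4′-di-tert-butyl-2,2′-bipyridine, Mn powder, DMA, high dilution), in which the alkenylnickel species formed at C13 captures the C14 radical. This route sets out from 21, comes back at 23 and makes no new compound (F0).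

Step 11. Acylation may occur at the C8 enolate instead of C12, the second deprotonation may be incomplete, and the amide base may attack the iodide. Fallback: kinetic enolate acylation is replaced by a thermodynamically controlled condensation. Heating 18 with tert-butoxybis(dimethylamino)methane (toluene, 60 °C, nitrogen sweep to remove dimethylamine) should give the (E)-dimethylaminomethylidene lactone F1, because only the C12 methylene can lose two hydrogens to a conjugated enamine. Cold 1 M HCl/THF then hydrolyses the enamine. This route sets out from 18 and comes back at 20.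

Step 8. The β-methoxy enolate may eliminate methoxide, proton transfer to the lactone may stop the alkylation, and Claisen attack at the lactone carbonyl may compete. Fallback: the order of bond formation is inverted so that a stabilised, soft carbanion is alkylated. Acetal 12 and NH2OH·HCl give methyl 3-(hydroxyimino)propanoate F2, NCS gives methyl 3-chloro-3-(hydroxyimino)propanoate F3, and Et3N releases the nitrile oxide F4, which adds to alkyne 9 to give the methyl isoxazol-3-ylacetate F5. NaN(SiMe3)2 (1 equiv, THF, −78 °C) then forms the sodium enolate F6, and triflate 11 alkylates it at C8. This route sets out from 12 and 9 and comes back at 18.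

Further compounds

F0 | step 13 | none | none
F1 | step 11 | (E)-C12-dimethylaminomethylidene lactone derived from 18 (C8 epimer pair) | IC[C@@H](C(C)=C)C[C@@H]1O[C@]1(C)c2cc(no2)C(C(=O)OC)C[C@H]3C/C(=C\N(C)C)C(=O)O3
F2 | step 8 | methyl 3-(hydroxyimino)propanoate | ON=CCC(=O)OC
F3 | step 8 | methyl 3-chloro-3-(hydroxyimino)propanoate | ON=C(Cl)CC(=O)OC
F4 | step 8 | nitrile oxide from F3 (methoxycarbonylacetonitrile oxide) | [O-][N+]#CCC(=O)OC
F5 | step 8 | methyl 2-{5-[(2S,3S)-3-[(2R)-2-(iodomethyl)-3-methylbut-3-en-1-yl]-2-methyloxiran-2-yl]-1,2-oxazol-3-yl}acetate | IC[C@@H](C(C)=C)C[C@@H]1O[C@]1(C)c2cc(no2)CC(=O)OC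
F6 | step 8 | sodium enolate of F5 | IC[C@@H](C(C)=C)C[C@@H]1O[C@]1(C)c2cc(no2)C=C([O-])OC.[Na+]
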